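## Retrosynthetic overview

1. The aryl ketone comes from 3-(silyloxy)phenyllithium plus a neopentyl aldehyde (C1), then oxidation. The two 1,1-disubstituted alkenes are made late, by Wittig methylenation and by hydroboration/Suzuki coupling.
2. Quaternary C2 comes from prenylation and then methylation of a cis-β,γ-disubstituted γ-butyrolactone ("lactone A"). Its C=O is C1, and its ring O sits on the carbon that becomes the isopropenyl carbon.
3. C4 comes from α-prenylation of the isomeric trans γ-butyrolactone ("lactone B", C=O = C5). That carbonyl is then built into the CH2CH2C(Me)=CH2 chain.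
4. The key bond C2–C3 comes from an intermolecular Michael addition of dibenzyl malonate to (R)-5-methylfuran-2(5H)-one, made from (R)-propylene oxide. This step sets C3, which then controls C4 and C2.
5. Ring order: butenolide/lactone B is closed first and opened by lactol Wittig. Lactone A is closed by oxidative lactonisation and opened by LiAlH4. The target keeps only the arene ring.

Assumption: LDA, 9-BBN-H, DIBAL-H, TBAF and Dess–Martin periodinane are used as purchased. C1–C8 are the locants of the oct-7-en-1-one chain of the target, and Cγ is the carbinol carbon that ends as the central isopropenyl carbon.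

## Route

Step 1
Reactants: 1 (R)-2-methyloxirane; 2 (phenylsulfanyl)acetic acid
Product: 5 (5R)-5-methyl-3-(phenylsulfanyl)oxolan-2-one (C3 epimers), via dilithio dianion 3 (not isolated), via hydroxy acid 4 (not isolated)
Conditions: 2, LDA (2.1 equiv), THF, 0 °C; 1, 0 °C→rt; aq. HCl; TsOH (cat.), toluene, reflux
Reagents that add atoms: LDA, [Li+].CC(C)[N-]C(C)C (lithium, present only in 3)
Why: The carboxylic acid dianion opens the epoxide by SN2 at the CH2 terminus, so the C–O stereocentre stays R, and acid-catalysed lactonisation follows.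

Step 2
Reactants: 5 (5R)-5-methyl-3-(phenylsulfanyl)oxolan-2-one
Product: 6 (5R)-5-methyl-3-(phenylsulfinyl)oxolan-2-one (epimers at C3 and S)
Conditions: NaIO4 (1.05 equiv), MeOH–H2O, 0 °C→rt
Reagents that add atoms: sodium periodate, [Na+].[O-]I(=O)(=O)=O
Why: Periodate oxidises the sulfide and stops cleanly at the sulfoxide without touching C5.

Step 3
Reactants: 6 (5R)-5-methyl-3-(phenylsulfinyl)oxolan-2-one
Product: 7 (5R)-5-methylfuran-2(5H)-one
Conditions: toluene, reflux; distillation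
Reagents that add atoms: none
Why: Thermal sulfoxide syn-elimination can only use the C4 hydrogens and is neutral, so the conjugated butenolide forms without racemising C5.

Step 4
Reactants: 7 (5R)-5-methylfuran-2(5H)-one; 8 dibenzyl malonate
Product: 9 dibenzyl 2-[(2R,3R)-2-methyl-5-oxooxolan-3-yl]propanedioate (trans)
Conditions: 8 (1.2 equiv), NaH (10 mol %), THF, 0 °C→rt
Reagents that add atoms: none
Why: In this intermolecular Michael addition the soft malonate anion adds 1,4 from the face opposite the C5 methyl, which makes the C2–C3 bond and sets C3 (trans, expected >95:5), while catalytic base in an aprotic solvent keeps the lactone closed and limits C5–H exchange.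

Step 5
Reactants: 9 dibenzyl 2-[(2R,3R)-2-methyl-5-oxooxolan-3-yl]propanedioate
Product: 11 2-[(2R,3S)-2-methyl-5-oxooxolan-3-yl]acetic acid, via malonic acid 10 (not isolated)
Conditions: H2 (1 atm), 10% Pd/C, EtOAc, rt; filter; Cu2O (5 mol %), MeCN, reflux
Reagents that add atoms: none
Why: Benzyl ester hydrogenolysis and copper-catalysed malonic acid decarboxylation are neutral and run at 82 °C or below, so the lactone never opens and the two CH2C(=O) arms on C3 stay distinct.

Step 6
Reactants: 11 2-[(2R,3S)-2-methyl-5-oxooxolan-3-yl]acetic acid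
Product: 12 (4S,5R)-4-(2-hydroxyethyl)-5-methyloxolan-2-one
Conditions: BH3·THF (1.2 equiv), THF, 0 °C→rt; aq. work-up
Reagents that add atoms: none
Why: Borane reduces a free carboxylic acid (through the acyloxyborane) far faster than a lactone, which puts the two arms at different oxidation levels.

Step 7
Reactants: 12 (4S,5R)-4-(2-hydroxyethyl)-5-methyloxolan-2-one
Product: 13 (4S,5R)-4-[2-(tert-butyldiphenylsilyloxy)ethyl]-5-methyloxolan-2-one
Conditions: TBDPSCl, imidazole, DMF, rt
Reagents that add atoms: TBDPSCl, CC(C)(C)[Si](Cl)(c1ccccc1)c1ccccc1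
Why: Silyl ether protection of the primary alcohol blocks translactonisation and survives LDA, DIBAL-H and ylide.

Step 8
Reactants: 13 (4S,5R)-4-[2-(tert-butyldiphenylsilyloxy)ethyl]-5-methyloxolan-2-one; 14 1-bromo-3-methylbut-2-ene
Product: 16 (3S,4S,5R)-4-[2-(tert-butyldiphenylsilyloxy)ethyl]-5-methyl-3-(3-methylbut-2-enyl)oxolan-2-one (all-trans), via lithium enolate 15 (not isolated)
Conditions: LDA (1.1 equiv), THF, −78 °C; 14, −78→−30 °C
Reagents that add atoms: LDA, [Li+].CC(C)[N-]C(C)C (lithium, present only in 15)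
Why: In this lactone enolate alkylation (SN2 on an allylic bromide) the electrophile enters anti to the neighbouring ring-C4 side chain, which gives the all-trans lactone (also the thermodynamic epimer) and sets target C4.

Step 9
Reactants: 16 all-trans prenyl lactone
Product: 17 (3S,4S,5R)-4-[2-(tert-butyldiphenylsilyloxy)ethyl]-5-methyl-3-(3-methylbut-2-enyl)oxolan-2-ol (anomers)
Conditions: DIBAL-H (1.1 equiv), CH2Cl2, −78 °C; Rochelle salt
Reagents that add atoms: none
Why: In this DIBAL-H half-reduction the aluminium hemiacetal is stable at −78 °C, so reduction stops at the lactol and no stereocentre is touched.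

Step 10
Reactants: 17 lactol
Product: 18 (2R,3S,4R)-3-[2-(tert-butyldiphenylsilyloxy)ethyl]-4-ethenyl-7-methyloct-6-en-2-ol
Conditions: Ph3PCH3Br (3.0 equiv), KOtBu (2.9 equiv), THF, 0 °C; 17, 0 °C→rt
Reagents that add atoms: methyltriphenylphosphonium bromide, C[P+](c1ccccc1)(c1ccccc1)c1ccccc1.[Br-]
Why: Wittig methylenation takes place on the ring-opened hydroxy aldehyde tautomer, and the unstabilised ylide traps the aldehyde faster than it enolises, so target C4 is retained and the Cγ hydroxyl is released.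

Step 11
Reactants: 18 silyl ether alcohol
Product: 19 (3S,4R)-3-[(3R)-6-methylhepta-1,5-dien-3-yl]pentane-1,4-diol
Conditions: TBAF, THF, rt
Reagents that add atoms: none
Why: Fluoride-driven Si–O cleavage leaves alkenes and stereocentres unaffected.

Step 12
Reactants: 19 1,4-diol
Product: 21 (4S,5R)-5-methyl-4-[(3R)-6-methylhepta-1,5-dien-3-yl]oxolan-2-one (cis), via lactol 20 (not isolated)
Conditions: TEMPO (10 mol %), PhI(OAc)2 (2.5 equiv), CH2Cl2, rt
Reagents that add atoms: none
Why: In this TEMPO/PhI(OAc)2 oxidative lactonisation only the primary alcohol is oxidised, the aldehyde closes on the Cγ hydroxyl and the lactol is oxidised on, and because the ring now runs through the other arm the big C4-bearing group and the Cγ methyl are cis.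

Step 13
Reactants: 21 cis vinyl lactone; 22 2-bromopropene
Product: 24 (4S,5R)-4-[(5S)-2,8-dimethylnona-1,7-dien-5-yl]-5-methyloxolan-2-one, via B-alkyl-9-BBN 23 (not isolated)
Conditions: 9-BBN-H (1.3 equiv), THF, 0 °C→rt; 22, PdCl2(dppf) (5 mol %), aq. K3PO4, DMF, rt→40 °C; work-up at pH 4
Reagents that add atoms: 9-BBN-H, [H]B1C2CCCC1CCC2 (boron, present only in 23)
Why: In this hydroboration/B-alkyl Suzuki–Miyaura coupling 9-BBN takes the monosubstituted vinyl group over the trisubstituted prenyl alkene and the lactone, and sp3–sp2 coupling installs CH2CH2C(Me)=CH2 without touching C4.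

Step 14
Reactants: 24 lactone A; 14 1-bromo-3-methylbut-2-ene
Product: 26 (3R,4R,5R)-4-[(5S)-2,8-dimethylnona-1,7-dien-5-yl]-5-methyl-3-(3-methylbut-2-enyl)oxolan-2-one, via lithium enolate 25 (not isolated)
Conditions: LDA (1.1 equiv), THF, −78 °C; 14, −78→−20 °C
Reagents that add atoms: LDA, [Li+].CC(C)[N-]C(C)C (lithium, present only in 25)
Why: This lactone enolate alkylation occurs from the face opposite the two cis substituents, and the new centre is flattened again in the next step, so its dr does not matter.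

Step 15
Reactants: 26 α-prenyl lactone
Product: 28 (3S,4R,5R)-4-[(5S)-2,8-dimethylnona-1,7-dien-5-yl]-3,5-dimethyl-3-(3-methylbut-2-enyl)oxolan-2-one, via lithium enolate 27 (not isolated)
Conditions: LDA (1.5 equiv), THF–DMPU, −78→−30 °C; MeI (5 equiv), −78→0 °C
Reagents that add atoms: iodomethane, CI; LDA, [Li+].CC(C)[N-]C(C)C (lithium, present only in 27)
Why: This second enolate alkylation builds quaternary C2, because one face of planar enolate 27 is blocked by both the ring-C4 side chain and the ring-C5 methyl, so MeI enters from the open face and prenyl ends cis to the side chain, which is (S)-C2 of the target.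

Step 16
Reactants: 28 quaternary lactone
Product: 29 (2S,3R,4S)-3-[(1R)-1-hydroxyethyl]-2,7-dimethyl-2,4-bis(3-methylbut-2-enyl)oct-7-en-1-ol
Conditions: LiAlH4, THF, 0 °C→reflux; Fieser work-up
Reagents that add atoms: none
Why: LiAlH4 reduces even the hindered lactone to the 1,4-diol, and isolated alkenes and all stereocentres are inert.

Step 17
Reactants: 29 diol
Product: 30 (2S,3R,4S)-1-(tert-butyldimethylsilyloxy)-3-[(1R)-1-hydroxyethyl]-2,7-dimethyl-2,4-bis(3-methylbut-2-enyl)oct-7-ene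
Conditions: TBSCl (1.05 equiv), imidazole, CH2Cl2, 0 °C
Reagents that add atoms: TBSCl, CC(C)(C)[Si](C)(C)Cl
Why: In this selective silylation the primary (neopentyl) hydroxyl reacts much faster than the secondary hydroxyl buried next to C3.

Step 18
Reactants: 30 mono-TBS ether
Product: 31 (2S,3R,4S)-3-acetyl-1-(tert-butyldimethylsilyloxy)-2,7-dimethyl-2,4-bis(3-methylbut-2-enyl)oct-7-ene
Conditions: Dess–Martin periodinane, CH2Cl2, rt
Reagents that add atoms: none
Why: Dess–Martin oxidation is mild, tolerates electron-rich alkenes and does not epimerise the hindered C3–H.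

Step 19
Reactants: 31 methyl ketone
Product: 32 (2S,3S,4S)-1-(tert-butyldimethylsilyloxy)-2,7-dimethyl-2,4-bis(3-methylbut-2-enyl)-3-(prop-1-en-2-yl)oct-7-ene
Conditions: Ph3PCH3Br (5 equiv), KOtBu (4.8 equiv), toluene, 0→80 °C
Reagents that add atoms: methyltriphenylphosphonium bromide, C[P+](c1ccccc1)(c1ccccc1)c1ccccc1.[Br-]
Why: Wittig methylenation under hindered-ketone conditions sees no other carbonyl, reversible enolisation occurs at CH3 and not at the shielded C3–H, and the isopropenyl group forms with C3 intact.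

Step 20
Reactants: 32 TBS ether
Product: 33 (2S,3S,4S)-2,7-dimethyl-2,4-bis(3-methylbut-2-enyl)-3-(prop-1-en-2-yl)oct-7-en-1-ol
Conditions: TBAF, THF, rt→45 °C
Reagents that add atoms: none
Why: Fluoride desilylation avoids acid, so the acid-sensitive alkenes survive.

Step 21
Reactants: 33 neopentyl alcohol
Product: 34 (2S,3S,4S)-2,7-dimethyl-2,4-bis(3-methylbut-2-enyl)-3-(prop-1-en-2-yl)oct-7-enal
Conditions: Dess–Martin periodinane, CH2Cl2, rt
Reagents that add atoms: none
Why: Dess–Martin oxidation stops at the aldehyde, which has no α-hydrogen and cannot epimerise.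

Step 22
Reactants: 35 3-bromophenol
Product: 36 (3-bromophenoxy)(tert-butyl)dimethylsilane
Conditions: TBSCl, imidazole, DMF, rt
Reagents that add atoms: TBSCl, CC(C)(C)[Si](C)(C)Cl
Why: The phenol silyl ether survives aryllithium chemistry (no ortho relationship, so no silyl shift) and is later removable with fluoride.

Step 23
Reactants: 36 (3-bromophenoxy)(tert-butyl)dimethylsilane; 34 aldehyde
Product: 38 (2S,3S,4S)-1-[3-(tert-butyldimethylsilyloxy)phenyl]-2,7-dimethyl-2,4-bis(3-methylbut-2-enyl)-3-(prop-1-en-2-yl)oct-7-en-1-ol (C1 epimers), via aryllithium 37 (not isolated)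
Conditions: 36 (1.8 equiv), n-BuLi, THF, −78 °C; 34, −78→0 °C; H2O
Reagents that add atoms: n-butyllithium, [Li]CCCC (lithium, present only in 37)
Why: Bromine–lithium exchange is followed by 1,2-addition of a small, reactive aryllithium to a non-enolisable aldehyde, and the new carbinol centre is removed in the next step.

Step 24
Reactants: 38 benzylic alcohol
Product: 39 (2S,3S,4S)-1-[3-(tert-butyldimethylsilyloxy)phenyl]-2,7-dimethyl-2,4-bis(3-methylbut-2-enyl)-3-(prop-1-en-2-yl)oct-7-en-1-one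
Conditions: Dess–Martin periodinane, CH2Cl2, rt
Reagents that add atoms: none
Why: Dess–Martin oxidation handles hindered benzylic alcohols, and the ketone has a quaternary α-carbon, so nothing can epimerise.

Step 25
Reactants: 39 silyl-protected ketone
Product: 40 (2S,3S,4S)-1-(3-hydroxyphenyl)-2,7-dimethyl-2,4-bis(3-methylbut-2-enyl)-3-(prop-1-en-2-yl)oct-7-en-1-one
Conditions: TBAF, AcOH (1:1), THF, 0 °C
Reagents that add atoms: none
Why: Buffered fluoride cleaves the aryl silyl ether within minutes and leaves ketone, alkenes and stereocentres untouched.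

## Compound list

1 | (R)-2-methyloxirane | C[C@@H]1CO1 | starting material
2 | (phenylsulfanyl)acetic acid | OC(=O)CSc1ccccc1 | starting material
3 | dilithium dianion of 2 (not isolated) | [Li+].[Li+].[O-]C([O-])=CSc1ccccc1 | intermediate
4 | (4R)-4-hydroxy-2-(phenylsulfanyl)pentanoic acid, C2 epimers (not isolated) | C[C@@H](O)CC(Sc1ccccc1)C(=O)O | intermediate
5 | (5R)-5-methyl-3-(phenylsulfanyl)oxolan-2-one, C3 epimers | C[C@@H]1CC(Sc2ccccc2)C(=O)O1 | intermediate
6 | (5R)-5-methyl-3-(phenylsulfinyl)oxolan-2-one, epimers at C3 and S | C[C@@H]1CC(S(=O)c2ccccc2)C(=O)O1 | intermediate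
7 | (5R)-5-methylfuran-2(5H)-one | C[C@@H]1C=CC(=O)O1 | intermediate
8 | dibenzyl malonate | O=C(CC(=O)OCc1ccccc1)OCc1ccccc1 | starting material
9 | dibenzyl 2-[(2R,3R)-2-methyl-5-oxooxolan-3-yl]propanedioate | C[C@H]1OC(=O)C[C@@H]1C(C(=O)OCc2ccccc2)C(=O)OCc3ccccc3 | intermediate
10 | 2-[(2R,3R)-2-methyl-5-oxooxolan-3-yl]propanedioic acid (not isolated) | C[C@H]1OC(=O)C[C@@H]1C(C(=O)O)C(=O)O | intermediate
11 | 2-[(2R,3S)-2-methyl-5-oxooxolan-3-yl]acetic acid | C[C@H]1OC(=O)C[C@@H]1CC(=O)O | intermediate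
12 | (4S,5R)-4-(2-hydroxyethyl)-5-methyloxolan-2-one | C[C@H]1OC(=O)C[C@@H]1CCO | intermediate
13 | (4S,5R)-4-[2-(tert-butyldiphenylsilyloxy)ethyl]-5-methyloxolan-2-one | C[C@H]1OC(=O)C[C@@H]1CCO[Si](c2ccccc2)(c3ccccc3)C(C)(C)C | intermediate
14 | 1-bromo-3-methylbut-2-ene (prenyl bromide) | CC(C)=CCBr | starting material
15 | lithium enolate of 13 (not isolated) | [Li+].C[C@H]1OC([O-])=C[C@@H]1CCO[Si](c2ccccc2)(c3ccccc3)C(C)(C)C | intermediate
16 | (3S,4S,5R)-4-[2-(tert-butyldiphenylsilyloxy)ethyl]-5-methyl-3-(3-methylbut-2-enyl)oxolan-2-one | C[C@H]1OC(=O)[C@@H](CC=C(C)C)[C@@H]1CCO[Si](c2ccccc2)(c3ccccc3)C(C)(C)C | intermediate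
17 | (3S,4S,5R)-4-[2-(tert-butyldiphenylsilyloxy)ethyl]-5-methyl-3-(3-methylbut-2-enyl)oxolan-2-ol, anomers | C[C@H]1OC(O)[C@@H](CC=C(C)C)[C@@H]1CCO[Si](c2ccccc2)(c3ccccc3)C(C)(C)C | intermediate
18 | (2R,3S,4R)-3-[2-(tert-butyldiphenylsilyloxy)ethyl]-4-ethenyl-7-methyloct-6-en-2-ol | C=C[C@@H](CC=C(C)C)[C@H](CCO[Si](c1ccccc1)(c2ccccc2)C(C)(C)C)[C@@H](C)O | intermediate
19 | (3S,4R)-3-[(3R)-6-methylhepta-1,5-dien-3-yl]pentane-1,4-diol | C=C[C@@H](CC=C(C)C)[C@H](CCO)[C@@H](C)O | intermediate
20 | (4S,5R)-5-methyl-4-[(3R)-6-methylhepta-1,5-dien-3-yl]oxolan-2-ol, anomers (not isolated) | C[C@H]1OC(O)C[C@H]1[C@@H](C=C)CC=C(C)C | intermediate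
21 | (4S,5R)-5-methyl-4-[(3R)-6-methylhepta-1,5-dien-3-yl]oxolan-2-one (cis) | C[C@H]1OC(=O)C[C@H]1[C@@H](C=C)CC=C(C)C | intermediate
22 | 2-bromopropene | CC(Br)=C | starting material
23 | B-alkyl-9-BBN adduct of 21 (not isolated) | C[C@H]1OC(=O)C[C@H]1[C@@H](CCB2C3CCCC2CCC3)CC=C(C)C | intermediate
24 | (4S,5R)-4-[(5S)-2,8-dimethylnona-1,7-dien-5-yl]-5-methyloxolan-2-one | C[C@H]1OC(=O)C[C@H]1[C@@H](CCC(C)=C)CC=C(C)C | intermediate
25 | lithium enolate of 24 (not isolated) | [Li+].C[C@H]1OC([O-])=C[C@H]1[C@@H](CCC(C)=C)CC=C(C)C | intermediate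
26 | (3R,4R,5R)-4-[(5S)-2,8-dimethylnona-1,7-dien-5-yl]-5-methyl-3-(3-methylbut-2-enyl)oxolan-2-one | C[C@H]1OC(=O)[C@H](CC=C(C)C)[C@H]1[C@@H](CCC(C)=C)CC=C(C)C | intermediate
27 | lithium enolate of 26 (not isolated) | [Li+].C[C@H]1OC([O-])=C(CC=C(C)C)[C@H]1[C@@H](CCC(C)=C)CC=C(C)C | intermediate
28 | (3S,4R,5R)-4-[(5S)-2,8-dimethylnona-1,7-dien-5-yl]-3,5-dimethyl-3-(3-methylbut-2-enyl)oxolan-2-one | C[C@H]1OC(=O)[C@@](C)(CC=C(C)C)[C@H]1[C@@H](CCC(C)=C)CC=C(C)C | intermediate
29 | (2S,3R,4S)-3-[(1R)-1-hydroxyethyl]-2,7-dimethyl-2,4-bis(3-methylbut-2-enyl)oct-7-en-1-ol | OC[C@@](C)(CC=C(C)C)[C@H]([C@@H](C)O)[C@@H](CCC(C)=C)CC=C(C)C | intermediate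
30 | (2S,3R,4S)-1-(tert-butyldimethylsilyloxy)-3-[(1R)-1-hydroxyethyl]-2,7-dimethyl-2,4-bis(3-methylbut-2-enyl)oct-7-ene | CC(C)(C)[Si](C)(C)OC[C@@](C)(CC=C(C)C)[C@H]([C@@H](C)O)[C@@H](CCC(C)=C)CC=C(C)C | intermediate
31 | (2S,3R,4S)-3-acetyl-1-(tert-butyldimethylsilyloxy)-2,7-dimethyl-2,4-bis(3-methylbut-2-enyl)oct-7-ene | CC(C)(C)[Si](C)(C)OC[C@@](C)(CC=C(C)C)[C@H](C(C)=O)[C@@H](CCC(C)=C)CC=C(C)C | intermediate
32 | (2S,3S,4S)-1-(tert-butyldimethylsilyloxy)-2,7-dimethyl-2,4-bis(3-methylbut-2-enyl)-3-(prop-1-en-2-yl)oct-7-ene | CC(C)(C)[Si](C)(C)OC[C@@](C)(CC=C(C)C)[C@H](C(C)=C)[C@@H](CCC(C)=C)CC=C(C)C | intermediate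
33 | (2S,3S,4S)-2,7-dimethyl-2,4-bis(3-methylbut-2-enyl)-3-(prop-1-en-2-yl)oct-7-en-1-ol | OC[C@@](C)(CC=C(C)C)[C@H](C(C)=C)[C@@H](CCC(C)=C)CC=C(C)C | intermediate
34 | (2S,3S,4S)-2,7-dimethyl-2,4-bis(3-methylbut-2-enyl)-3-(prop-1-en-2-yl)oct-7-enal | O=C[C@@](C)(CC=C(C)C)[C@H](C(C)=C)[C@@H](CCC(C)=C)CC=C(C)C | intermediate
35 | 3-bromophenol | Oc1cccc(Br)c1 | starting material
36 | (3-bromophenoxy)(tert-butyl)dimethylsilane | CC(C)(C)[Si](C)(C)Oc1cccc(Br)c1 | intermediate
37 | 3-(tert-butyldimethylsilyloxy)phenyllithium (not isolated) | CC(C)(C)[Si](C)(C)Oc1cccc([Li])c1 | intermediate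
38 | (2S,3S,4S)-1-[3-(tert-butyldimethylsilyloxy)phenyl]-2,7-dimethyl-2,4-bis(3-methylbut-2-enyl)-3-(prop-1-en-2-yl)oct-7-en-1-ol, C1 epimers | CC(C)(C)[Si](C)(C)Oc1cccc(c1)C(O)[C@@](C)(CC=C(C)C)[C@H](C(C)=C)[C@@H](CCC(C)=C)CC=C(C)C | intermediate
39 | (2S,3S,4S)-1-[3-(tert-butyldimethylsilyloxy)phenyl]-2,7-dimethyl-2,4-bis(3-methylbut-2-enyl)-3-(prop-1-en-2-yl)oct-7-en-1-one | CC(C)(C)[Si](C)(C)Oc1cccc(c1)C(=O)[C@@](C)(CC=C(C)C)[C@H](C(C)=C)[C@@H](CCC(C)=C)CC=C(C)C | intermediate
40 | (2S,3S,4S)-1-(3-hydroxyphenyl)-2,7-dimethyl-2,4-bis(3-methylbut-2-enyl)-3-(prop-1-en-2-yl)oct-7-en-1-one | C=C(C)CC[C@@H](CC=C(C)C)[C@@H](C(=C)C)[C@](C)(CC=C(C)C)C(=O)c1cccc(O)c1 | target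

## Step count and risks

Total step count: 25. Longest linear sequence: 24 steps (steps 1–21 and 23–25). Step 22 is a one-step side branch.

Until step 18 the extra centre Cγ is still present. Any stereochemical leak at C2, C3 or C4 therefore gives a separable diastereomer, not the enantiomer.

**Step 19 (methylenation of the very hindered, enolisable ketone).** The ylide may only enolise the ketone, or react too slowly. The fallback sets out from 31 and comes back at 32. It uses the easy enolisation at CH3 instead of fighting it. KHMDS and PhNTf2 (THF, −78 °C) give (2S,3R,4S)-1-(tert-butyldimethylsilyloxy)-2,7-dimethyl-2,4-bis(3-methylbut-2-enyl)-3-[1-(trifluoromethylsulfonyloxy)ethenyl]oct-7-ene F7. Coupling of F7 with Me2CuLi (Et2O, −15 °C) puts the methyl group on the vinyl carbon and gives 32. The carbonyl carbon is never attacked by a bulky reagent and C3–H is never exposed to an equilibrating base.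

**Step 15 (quaternary centre).** The α-hydrogen of 26 lies on the shielded face, so deprotonation may be incomplete. The fallback sets out from 24 and comes back at 28 through the same enolate 27. It generates that enolate by conjugate addition instead of deprotonation.
- Enolate 25 is trapped with Eschenmoser's salt to give (3S,4R,5R)-3-[(dimethylamino)methyl]-4-[(5S)-2,8-dimethylnona-1,7-dien-5-yl]-5-methyloxolan-2-one F4.
- MeI converts F4 into the trimethylammonium iodide F5.
- Aqueous NaHCO3 eliminates F5 to (4R,5R)-4-[(5S)-2,8-dimethylnona-1,7-dien-5-yl]-5-methyl-3-methylideneoxolan-2-one F6.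
- Lithium bis(2-methylprop-1-enyl)cuprate adds 1,4 to the exocyclic methylene of F6. This creates the prenyl chain and enolate 27 in one stroke.
- MeI (DMPU) then alkylates 27 from the same open face to give 28.

**Step 4 (key Michael addition).** The basic malonate may remove C5–H of 7, which would cause racemisation or drift to the β,γ-isomer. The fallback sets out from 7 and comes back at 11. It makes the same bond without base, as a Mukaiyama–Michael reaction.
- Benzyl acetate (LDA, TBSCl, THF–DMPU, −78 °C) gives 1-benzyloxy-1-(tert-butyldimethylsilyloxy)ethene F1.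
- F1 adds to 7 under TBSOTf catalysis (CH2Cl2, −78 °C), anti to the methyl group. This gives benzyl 2-[(2R,3S)-5-(tert-butyldimethylsilyloxy)-2-methyl-2,3-dihydrofuran-3-yl]acetate F2.
- Mild acid hydrolysis gives benzyl 2-[(2R,3S)-2-methyl-5-oxooxolan-3-yl]acetate F3.
- Hydrogenolysis (H2, Pd/C, EtOAc) gives 11, so the decarboxylation is bypassed as well.

## Further compounds

F1 | step 4 | 1-benzyloxy-1-(tert-butyldimethylsilyloxy)ethene | C=C(OCc1ccccc1)O[Si](C)(C)C(C)(C)C
F2 | step 4 | benzyl 2-[(2R,3S)-5-(tert-butyldimethylsilyloxy)-2-methyl-2,3-dihydrofuran-3-yl]acetate | C[C@H]1OC(O[Si](C)(C)C(C)(C)C)=C[C@@H]1CC(=O)OCc2ccccc2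
F3 | step 4 | benzyl 2-[(2R,3S)-2-methyl-5-oxooxolan-3-yl]acetate | C[C@H]1OC(=O)C[C@@H]1CC(=O)OCc2ccccc2
F4 | step 15 | (3S,4R,5R)-3-[(dimethylamino)methyl]-4-[(5S)-2,8-dimethylnona-1,7-dien-5-yl]-5-methyloxolan-2-one | C[C@H]1OC(=O)[C@H](CN(C)C)[C@H]1[C@@H](CCC(C)=C)CC=C(C)C
F5 | step 15 | trimethylammonium iodide (methiodide) of F4 | C[C@H]1OC(=O)[C@H](C[N+](C)(C)C)[C@H]1[C@@H](CCC(C)=C)CC=C(C)C.[I-]
F6 | step 15 | (4R,5R)-4-[(5S)-2,8-dimethylnona-1,7-dien-5-yl]-5-methyl-3-methylideneoxolan-2-one | C[C@H]1OC(=O)C(=C)[C@H]1[C@@H](CCC(C)=C)CC=C(C)C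
F7 | step 19 | (2S,3R,4S)-1-(tert-butyldimethylsilyloxy)-2,7-dimethyl-2,4-bis(3-methylbut-2-enyl)-3-[1-(trifluoromethylsulfonyloxy)ethenyl]oct-7-ene | CC(C)(C)[Si](C)(C)OC[C@@](C)(CC=C(C)C)[C@H](C(=C)OS(=O)(=O)C(F)(F)F)[C@@H](CCC(C)=C)CC=C(C)C
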